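**Retrosynthetic overview**
- The ring B pivalate is removed last. Before that, the two prenyl C–C bonds at C3 and C5 of ring A are cut (phenoxide C-alkylation), and the C6 hydroxyl is traced back to a methyl ether cleaved by BCl3 under chelation control.
- The strategy rests on ring A carrying the aroyl carbon on C1, a hydroxyl on the neighbouring C2 and a second oxygen on C6. The adjacent C1–C(=O) and C2–O bonds are cut together, back to 3,5-dimethoxybenzyne (triple bond C1≡C2, its methoxy groups becoming C6–O and C4–O) and a 3-acyloxybenzoic acid.
- The aryne is stored as an ortho-silylaryl triflate, made from 3,5-dimethoxyphenol by carbamate-directed ortho-lithiation, silylation and triflation. The acid partner comes from 3-hydroxybenzoic acid by pivaloylation.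
- Both benzene rings are bought, so no ring is formed in the route; a four-membered benzoxete appears only transiently in the key step.

Key step: step 5

Remark: the target has no stereocentre and both side-chain alkenes end in two identical methyl groups, so no configuration has to be controlled.

**Route**

Step 1
Reactants: 1 3,5-dimethoxyphenol
Product: 2 3,5-dimethoxyphenyl N-isopropylcarbamate
Conditions: i-PrNCO (1.2 equiv), Et3N (0.2 equiv), CH2Cl2, rt
Reagents that add atoms: isopropyl isocyanate, CC(C)N=C=O
Why: Amine-catalysed addition of the phenol O–H across the isocyanate (carbamoylation) is clean for an unhindered phenol and installs the N-isopropylcarbamate that later directs metalation and can be removed under mild base.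

Step 2
Reactants: 2 3,5-dimethoxyphenyl N-isopropylcarbamate
Product: 6 3,5-dimethoxy-2-(trimethylsilyl)phenyl N-isopropylcarbamate, via N-silylated carbamate 3 (not isolated), via ortho-lithiated N-silyl carbamate 4 (not isolated), via N-silyl C-silyl carbamate 5 (not isolated)
Conditions: Me3SiOTf (1.1 equiv), TMEDA (1.1 equiv), Et2O, 0 °C → rt; then n-BuLi (2.2 equiv), TMEDA (2 equiv), −78 °C; then Me3SiCl (3 equiv), −78 °C → rt; aq. NaHSO4 work-up
Reagents that add atoms: chlorotrimethylsilane, C[Si](C)(C)Cl
Why: Directed ortho-metalation, in which in situ N-silylation masks the N–H, the carbamate (the strongest director on the ring) and the C3 methoxy group together place lithium at C2 between them (C6 is equivalent by symmetry, C4 lies between two weaker methoxy directors), Me3SiCl traps the aryllithium, and the N-silyl group is hydrolysed on acidic work-up.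

Step 3
Reactants: 6 3,5-dimethoxy-2-(trimethylsilyl)phenyl N-isopropylcarbamate
Product: 8 3,5-dimethoxy-2-(trimethylsilyl)phenyl trifluoromethanesulfonate, via DBU salt of 3,5-dimethoxy-2-(trimethylsilyl)phenol 7 (not isolated)
Conditions: DBU (1.5 equiv), Et2NH (1.2 equiv), MeCN, 40 °C; then PhNTf2 (1.5 equiv), rt
Reagents that add atoms: N-phenylbis(trifluoromethanesulfonimide), O=S(=O)(N(c1ccccc1)S(=O)(=O)C(F)(F)F)C(F)(F)F
Why: E1cB carbamate cleavage followed by O-triflation in one pot, in which DBU removes the N–H proton, the phenoxide and isopropyl isocyanate separate, diethylamine traps the isocyanate as a urea, and PhNTf2 sulfonylates the phenoxide under conditions mild enough to keep the aryl C–Si bond.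

Step 4
Reactants: 9 3-hydroxybenzoic acid
Product: 10 3-(pivaloyloxy)benzoic acid
Conditions: PivCl (1.1 equiv), aq. NaOH (2.2 equiv), THF–H2O, 0 °C; then aq. HCl to pH 2
Reagents that add atoms: pivaloyl chloride, CC(C)(C)C(=O)Cl
Why: Schotten–Baumann acylation, in which the phenoxide of the dianion is acylated, any mixed anhydride at the carboxylate is hydrolysed in the aqueous base, and acidification returns the free acid with the phenol masked as a hindered ester that should tolerate fluoride and arynes.

Step 5
Reactants: 8 3,5-dimethoxy-2-(trimethylsilyl)phenyl trifluoromethanesulfonate; 10 3-(pivaloyloxy)benzoic acid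
Product: 14 3-(2-hydroxy-4,6-dimethoxybenzoyl)phenyl pivalate, via 3,5-dimethoxybenzyne 11 (not isolated), via aryl caesium ester 12 (not isolated), via benzoxete alkoxide 13 (not isolated)
Conditions: 8 (1.5 equiv), 10 (1.0 equiv), CsF (4 equiv), THF, 125 °C, sealed tube
Reagents that add atoms: none
Why: Fluoride attacks silicon of 8 and triflate departs, releasing aryne 11; the caesium carboxylate of 10 then adds through oxygen to the aryne carbon remote from the flanking methoxy group, giving aryl anion 12 at the carbon between the new ester oxygen and that methoxy group. The anion attacks the ester carbonyl just formed in a 4-exo-trig closure to benzoxete alkoxide 13, which reopens by C–O cleavage to the ortho-acylphenoxide, so the C1–C(=O) and C2–O bonds of ring A are made in one operation and no ring remains closed. The closest known reaction type is the fluoride-induced insertion of arynes into the C–O bond of carboxylic acids, an intramolecular anionic acyl transfer related to the anionic Fries shift, which gives ortho-hydroxyaryl ketones. No stereocentre is formed. The step needs regioselectivity across the triple bond, which the methoxy group next to the aryne secures by stabilising the adjacent anion inductively and distorting the aryne so that the distal, less hindered carbon accepts oxygen; it also needs acyl transfer to outrun protonation of 12, which THF at high temperature favours, and attack on the new aryl ester in preference to the remote hindered pivalate, which the intramolecular delivery ensures.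

Step 6
Reactants: 14 3-(2-hydroxy-4,6-dimethoxybenzoyl)phenyl pivalate
Product: 15 3-(2,6-dihydroxy-4-methoxybenzoyl)phenyl pivalate
Conditions: BCl3 (3 equiv, 1 M in CH2Cl2), CH2Cl2, −78 °C → rt; aq. HCl work-up
Reagents that add atoms: none
Why: Chelation-controlled Lewis acid cleavage of an aryl methyl ether, in which BCl3 (in excess, since the free C2 phenol consumes the first equivalent) binds the ketone oxygen and the flanking C6 methoxy oxygen and chloride removes that methyl group, while the unchelated C4 methyl ether and the aryl pivalate lack this activation and should survive at or below room temperature.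

Step 7
Reactants: 15 3-(2,6-dihydroxy-4-methoxybenzoyl)phenyl pivalate; 16 prenyl bromide (1-bromo-3-methylbut-2-ene)
Product: 18 3-[2,6-dihydroxy-4-methoxy-3,5-bis(3-methylbut-2-en-1-yl)benzoyl]phenyl pivalate, via mono-C-prenylated ketone 17 (not isolated)
Conditions: 16 (2.3 equiv), DBU (2.5 equiv), THF, 0 °C → rt
Reagents that add atoms: none
Why: Phenoxide C-alkylation of an acylphloroglucinol-type nucleus, in which the phenoxide charge is delocalised onto C3 and C5 (each ortho to one hydroxyl and para to the other, and the only free ring carbons), so SN2 attack on prenyl bromide and re-aromatisation should install first one and then the second prenyl group, while the non-nucleophilic amidine base in THF leaves the pivalate intact.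

Step 8
Reactants: 18 3-[2,6-dihydroxy-4-methoxy-3,5-bis(3-methylbut-2-en-1-yl)benzoyl]phenyl pivalate
Product: 19 (2,6-dihydroxy-4-methoxy-3,5-bis(3-methylbut-2-en-1-yl)phenyl)(3-hydroxyphenyl)methanone
Conditions: K2CO3 (2 equiv), MeOH, rt, argon; aq. NH4Cl work-up
Reagents that add atoms: none
Why: Base-mediated transesterification (methanolysis) of the aryl ester, in which methoxide formed from K2CO3 in methanol attacks the pivaloyl carbonyl and expels the ring B phenoxide, while the prenyl groups, the methyl ether and the diaryl ketone are inert.

**Compound list**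

1 | 3,5-dimethoxyphenol | COc1cc(O)cc(OC)c1 | starting material
2 | 3,5-dimethoxyphenyl N-isopropylcarbamate | COc1cc(OC)cc(OC(=O)NC(C)C)c1 | intermediate
3 | 3,5-dimethoxyphenyl N-isopropyl-N-(trimethylsilyl)carbamate | COc1cc(OC)cc(OC(=O)N(C(C)C)[Si](C)(C)C)c1 | intermediate (not isolated)
4 | 2-lithio-3,5-dimethoxyphenyl N-isopropyl-N-(trimethylsilyl)carbamate | COc1cc(OC)c([Li])c(OC(=O)N(C(C)C)[Si](C)(C)C)c1 | intermediate (not isolated)
5 | 3,5-dimethoxy-2-(trimethylsilyl)phenyl N-isopropyl-N-(trimethylsilyl)carbamate | COc1cc(OC)c([Si](C)(C)C)c(OC(=O)N(C(C)C)[Si](C)(C)C)c1 | intermediate (not isolated)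
6 | 3,5-dimethoxy-2-(trimethylsilyl)phenyl N-isopropylcarbamate | COc1cc(OC)c([Si](C)(C)C)c(OC(=O)NC(C)C)c1 | intermediate
7 | 1,8-diazabicyclo[5.4.0]undec-7-enium 3,5-dimethoxy-2-(trimethylsilyl)phenoxide | COc1cc(OC)c([Si](C)(C)C)c([O-])c1.C1CCC2=[NH+]CCCN2CC1 | intermediate (not isolated)
8 | 3,5-dimethoxy-2-(trimethylsilyl)phenyl trifluoromethanesulfonate | COc1cc(OC)c([Si](C)(C)C)c(OS(=O)(=O)C(F)(F)F)c1 | intermediate
9 | 3-hydroxybenzoic acid | OC(=O)c1cccc(O)c1 | starting material
10 | 3-(pivaloyloxy)benzoic acid | CC(C)(C)C(=O)Oc1cccc(C(=O)O)c1 | intermediate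
11 | 3,5-dimethoxybenzyne (1,2-didehydro-3,5-dimethoxybenzene) | COC1=CC(OC)=CC#C1 | intermediate (not isolated)
12 | 2-caesio-3,5-dimethoxyphenyl 3-(pivaloyloxy)benzoate | COc1cc(OC)c([Cs])c(OC(=O)c2cccc(OC(=O)C(C)(C)C)c2)c1 | intermediate (not isolated)
13 | caesium 4,6-dimethoxy-2-[3-(pivaloyloxy)phenyl]-2H-benzoxet-2-olate (oxete ring fused to the arene, oxygen on the former C–OTf carbon) | [Cs+].COc1cc(OC)c2c(c1)OC2([O-])c1cccc(OC(=O)C(C)(C)C)c1 | intermediate (not isolated)
14 | 3-(2-hydroxy-4,6-dimethoxybenzoyl)phenyl pivalate | CC(C)(C)C(=O)Oc1cccc(c1)C(=O)c1c(O)cc(OC)cc1OC | intermediate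
15 | 3-(2,6-dihydroxy-4-methoxybenzoyl)phenyl pivalate | CC(C)(C)C(=O)Oc1cccc(c1)C(=O)c1c(O)cc(OC)cc1O | intermediate
16 | prenyl bromide (1-bromo-3-methylbut-2-ene) | CC(C)=CCBr | starting material
17 | 3-[2,6-dihydroxy-4-methoxy-3-(3-methylbut-2-en-1-yl)benzoyl]phenyl pivalate | CC(C)(C)C(=O)Oc1cccc(c1)C(=O)c1c(O)cc(OC)c(CC=C(C)C)c1O | intermediate (not isolated)
18 | 3-[2,6-dihydroxy-4-methoxy-3,5-bis(3-methylbut-2-en-1-yl)benzoyl]phenyl pivalate | CC(C)(C)C(=O)Oc1cccc(c1)C(=O)c1c(O)c(CC=C(C)C)c(OC)c(CC=C(C)C)c1O | intermediate
19 | (2,6-dihydroxy-4-methoxy-3,5-bis(3-methylbut-2-en-1-yl)phenyl)(3-hydroxyphenyl)methanone | COc1c(CC=C(C)C)c(O)c(C(=O)c2cccc(O)c2)c(O)c1CC=C(C)C | target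

**Step count**
Total: 8 steps. Longest linear sequence: 7 steps (steps 1, 2, 3, 5, 6, 7, 8); step 4 prepares the acid partner on a side branch.

**Steps most likely to fail**

Step 5 (aryne insertion). The aryl anion may be protonated before it reaches the ester carbonyl, which would stop the sequence at simple O-arylation of the acid. The product phenoxide may also add to a second aryne, and hot fluoride may erode the pivalate. The fallback uses Friedel–Crafts chemistry, sets out from 10 and comes back at 14. Compound 10 is converted with oxalyl chloride and catalytic DMF in CH2Cl2 into 3-(chlorocarbonyl)phenyl pivalate F1. F1 acylates commercial 1,3,5-trimethoxybenzene under AlCl3 in CH2Cl2 at 0 °C to give 3-(2,4,6-trimethoxybenzoyl)phenyl pivalate F2. One equivalent of BCl3 in CH2Cl2 at −78 to 0 °C should then cleave a single ortho methyl ether by chelation and deliver 14.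

Step 7 (double C-prenylation). Alkylation may occur on oxygen in competition with carbon, may stall after the first prenyl group, or may continue at an already substituted carbon to give dearomatised products. The fallback sets out from 15 and comes back at 18. Both phenols of 15 are O-alkylated with methyl 2-methylbut-3-yn-2-yl carbonate (CuCl2 cat., DBU, MeCN, 0 °C to rt) to give 3-{4-methoxy-2,6-bis[(2-methylbut-3-yn-2-yl)oxy]benzoyl}phenyl pivalate F3. Semihydrogenation of both alkynes (H2, Pd/CaCO3 poisoned with Pb(OAc)2, quinoline, EtOAc) gives 3-{4-methoxy-2,6-bis[(2-methylbut-3-en-2-yl)oxy]benzoyl}phenyl pivalate F4. Heating F4 in toluene at 110 °C should bring about two aromatic Claisen rearrangements, each delivering the allyl unit with inversion to the only free ortho carbon (C3 and C5), which gives 18.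

Step 6 (selective demethylation). Cleavage of the C6 methyl ether may stay incomplete once the C2 phenol has taken up boron, and forcing the reaction may cost the pivalate or the C4 methyl ether. The fallback sets out from 14 and comes back at 15. Excess BBr3 in CH2Cl2 at −78 °C to rt removes both methyl ethers to give 3-(2,4,6-trihydroxybenzoyl)phenyl pivalate F5. Me2SO4 (1.0 equiv) with K2CO3 in acetone at rt should then methylate only the C4 hydroxyl, the one hydroxyl that is neither hydrogen-bonded to nor flanking the ketone and the most acidic, which gives 15.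

**Further compounds**
F1 | step 5 | 3-(chlorocarbonyl)phenyl pivalate | CC(C)(C)C(=O)Oc1cccc(C(=O)Cl)c1
F2 | step 5 | 3-(2,4,6-trimethoxybenzoyl)phenyl pivalate | CC(C)(C)C(=O)Oc1cccc(c1)C(=O)c1c(OC)cc(OC)cc1OC
F3 | step 7 | 3-{4-methoxy-2,6-bis[(2-methylbut-3-yn-2-yl)oxy]benzoyl}phenyl pivalate | CC(C)(C)C(=O)Oc1cccc(c1)C(=O)c1c(OC(C)(C)C#C)cc(OC)cc1OC(C)(C)C#C
F4 | step 7 | 3-{4-methoxy-2,6-bis[(2-methylbut-3-en-2-yl)oxy]benzoyl}phenyl pivalate | CC(C)(C)C(=O)Oc1cccc(c1)C(=O)c1c(OC(C)(C)C=C)cc(OC)cc1OC(C)(C)C=C
F5 | step 6 | 3-(2,4,6-trihydroxybenzoyl)phenyl pivalate | CC(C)(C)C(=O)Oc1cccc(c1)C(=O)c1c(O)cc(O)cc1O
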